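**Plan**

1. Retrosynthesis: the C3 ketone, the C1–C10 oxirane, the lactone C12–O8 bond and the C5 angelate are removed first; the C1=C10 bond of the ten-membered carbocycle is then traced back to SO2 extrusion from an eleven-membered sulfone whose sulfur bridges C1 and C10; after that the S–C1 and S–C10 bonds, the C4=C15 methylidene, the C5–C6 bond (ketone boron aldol) and the C7–C8 bond (auxiliary aldol) are cut.
2. Forward: aldehyde C6–C10/C14 (carrying C11–C13) and ketone C1–C5 are joined at C5–C6; sulfur is attached at C10 and the thiacycle is closed at C1; oxidation and ring contraction give the carbocycle; the lactone ring, then the oxirane ring, are formed and the C3 ketone comes last.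
3. Enabling feature: the oxirane is cis-fused to the ten-membered ring C1–C10 (C1 is the epoxide CH, C10 carries methyl C14, ring bonds C1–C2 and C10–C9 on the same side), so it derives from a Z-trisubstituted C1=C10 olefin, the low-strain geometry in this ring and the one a cis-fused episulfone releases stereospecifically.
4. Stereochemistry: C7 and C8 come from the oxazolidinone auxiliary; C5 and C6 from the C3 silyloxy centre of the ketone (chiral pool, oxidized away at the end); C1 and C10 from face-selective epoxidation of the Z olefin; the angelate geometry comes with angelic acid.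

Key step: step 23

Remark: germacranolide locants (C1 oxirane CH, C10 oxirane carbon bearing C14, C12 lactone carbonyl on O–C8) are used for all intermediates; the C3 carbinol is a temporary stereocentre, made S because that configuration should steer the C5–C6 aldol and shield the α face in the epoxidation, and the C10 chain centre (from (R)-pent-4-en-2-ol) is immaterial; TBS = tert-butyldimethylsilyl, TES = triethylsilyl, PMB = 4-methoxybenzyl, Piv = pivaloyl, Ang = angeloyl.

**Route**

Step 1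
Reactants: 1 4-methyl hydrogen itaconate
Product: 3 methyl 3-(hydroxymethyl)but-3-enoate, via isobutyl mixed carbonic anhydride 2 (not isolated)
Conditions: i-BuOCOCl, N-methylmorpholine, THF, −15 °C; then NaBH4, H2O, 0 °C
Reagents that add atoms: none
Why: Activation of the free conjugated acid as a mixed carbonic anhydride lets NaBH4 reduce it to the allylic alcohol while the methyl ester stays (mixed-anhydride borohydride reduction).

Step 2
Reactants: 3 methyl 3-(hydroxymethyl)but-3-enoate
Product: 4 methyl 3-[(TBS-oxy)methyl]but-3-enoate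
Conditions: TBSCl, imidazole, CH2Cl2, 0 °C → rt
Reagents that add atoms: tert-butyldimethylsilyl chloride, CC(C)(C)[Si](C)(C)Cl
Why: Routine silylation of a primary alcohol; the TBS group is chosen over TES at C12 because it must survive the basic ring-closure and ring-contraction steps.

Step 3
Reactants: 4 methyl 3-[(TBS-oxy)methyl]but-3-enoate
Product: 5 3-[(TBS-oxy)methyl]but-3-enoic acid
Conditions: LiOH·H2O, THF/H2O, 0 °C; then 0.5 M HCl to pH 4
Reagents that add atoms: lithium hydroxide, [Li+].[OH-]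
Why: Cold saponification of the methyl ester, mild enough to leave the silyl ether and to keep the olefin out of conjugation.

Step 4
Reactants: 5 3-[(TBS-oxy)methyl]but-3-enoic acid; 6 (S)-4-benzyloxazolidin-2-one
Product: 9 (S)-4-benzyl-3-{3-[(TBS-oxy)methyl]but-3-enoyl}oxazolidin-2-one, via mixed pivalic anhydride 7 (not isolated), via lithium oxazolidinide 8 (not isolated)
Conditions: PivCl, Et3N, THF, −78 → 0 °C; then 6 pretreated with n-BuLi (THF, −78 °C), −78 → 0 °C; aq. NH4Cl
Reagents that add atoms: none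
Why: N-Acylation of the lithiated oxazolidinone by the mixed anhydride at low temperature (standard imide formation), cold enough to avoid isomerization of the β,γ-olefin.

Step 5
Reactants: 10 (R)-pent-4-en-2-ol
Product: 11 (R)-pent-4-en-2-yl pivalate
Conditions: PivCl, pyridine, 4-(dimethylamino)pyridine (cat.), CH2Cl2, 0 °C → rt
Reagents that add atoms: pivaloyl chloride, CC(C)(C)C(=O)Cl
Why: Acylation of the secondary alcohol; the pivalate should survive boron enolates, LiBH4 at 0 °C and silyl triflates and is later removed reductively without touching silyl or PMB ethers.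

Step 6
Reactants: 11 (R)-pent-4-en-2-yl pivalate
Product: 13 (R)-4-oxobutan-2-yl pivalate, via secondary ozonide 12 (not isolated)
Conditions: O3, CH2Cl2, −78 °C; then PPh3, −78 °C → rt
Reagents that add atoms: ozone, [O-][O+]=O
Why: Ozonolysis of the terminal alkene with reductive work-up gives the β-acyloxy aldehyde (C8–C10, C14), which is used without chromatography.

Step 7
Reactants: 9 but-3-enoyl imide; 13 (R)-4-oxobutan-2-yl pivalate
Product: 16 syn-aldol imide (C7 S; C8 R; free C8 hydroxyl), via Z(O) dibutylboron dienolate 14 (not isolated), via dibutylboron aldolate 15 (not isolated)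
Conditions: Bu2BOTf, Et3N, CH2Cl2, −78 → 0 °C; then 13, −78 → 0 °C; pH 7 buffer, MeOH, 30% H2O2, 0 °C
Reagents that add atoms: none
Why: Evans syn aldol: soft enolization gives the Z(O) boron dienolate, which reacts through its α-carbon in a chair Zimmerman–Traxler transition state on the face away from the benzyl group, setting C7 and C8 (C8–O syn to the C11 branch).

Step 8
Reactants: 16 syn-aldol imide
Product: 17 C8 triethylsilyl ether of 16
Conditions: TESOTf, 2,6-lutidine, CH2Cl2, −78 °C
Reagents that add atoms: triethylsilyl trifluoromethanesulfonate, CC[Si](CC)(CC)OS(=O)(=O)C(F)(F)F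
Why: Silyl triflate protection of the hindered aldol hydroxyl at low temperature avoids retro-aldol cleavage.

Step 9
Reactants: 17 C8 triethylsilyl ether
Product: 18 C6 primary alcohol (2R,4R,5R)-hexan-2-yl pivalate
Conditions: LiBH4, MeOH (1 equiv), THF, 0 °C
Reagents that add atoms: none
Why: Reductive removal of the auxiliary; LiBH4 attacks the activated exocyclic imide carbonyl much faster than the hindered pivalate.

Step 10
Reactants: 18 C6 primary alcohol
Product: 19 C6 aldehyde (C6–C10/C14 fragment with C11–C13)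
Conditions: Dess–Martin periodinane, NaHCO3, CH2Cl2, 0 °C → rt
Reagents that add atoms: none
Why: Buffered Dess–Martin oxidation is non-epimerizing for the α-branched β,γ-unsaturated aldehyde, which is used at once.

Step 11
Reactants: 20 tributyl(iodomethyl)stannane; 21 4-methoxybenzyl alcohol
Product: 23 tributyl[(4-methoxybenzyloxy)methyl]stannane, via sodium 4-methoxybenzyl oxide 22 (not isolated)
Conditions: NaH, THF/DMF, 0 °C → rt
Reagents that add atoms: none
Why: Williamson etherification of the alkoxide with the primary iodide.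

Step 12
Reactants: 24 (S)-3-hydroxydihydrofuran-2(3H)-one
Product: 25 (S)-3-(TBS-oxy)dihydrofuran-2(3H)-one
Conditions: TBSCl, imidazole, DMF, rt
Reagents that add atoms: tert-butyldimethylsilyl chloride, CC(C)(C)[Si](C)(C)Cl
Why: Routine silylation of the secondary alcohol that becomes the temporary C3 stereocentre.

Step 13
Reactants: 25 (S)-3-(TBS-oxy)dihydrofuran-2(3H)-one
Product: 26 (S)-2-(TBS-oxy)-4-hydroxy-N-methoxy-N-methylbutanamide
Conditions: MeONHMe·HCl, AlMe3, CH2Cl2, 0 °C → rt
Reagents that add atoms: N,O-dimethylhydroxylamine hydrochloride, CNOC.Cl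
Why: Aluminium-amide aminolysis of the lactone (Weinreb amide formation) opens the ring and frees the C1 hydroxyl; the product is used directly to avoid relactonization.

Step 14
Reactants: 26 hydroxy Weinreb amide
Product: 27 (S)-2-(TBS-oxy)-4-chloro-N-methoxy-N-methylbutanamide
Conditions: PPh3, N-chlorosuccinimide, CH2Cl2, 0 °C → rt
Reagents that add atoms: N-chlorosuccinimide, O=C1CCC(=O)N1Cl
Why: Appel-type chlorination of the primary alcohol; the chloride is a latent leaving group at C1 that needs no protecting group and is inert to the steps that follow.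

Step 15
Reactants: 27 chloro Weinreb amide; 23 tributyl[(4-methoxybenzyloxy)methyl]stannane
Product: 29 (S)-3-(TBS-oxy)-5-chloro-1-(PMB-oxy)pentan-2-one, via α-alkoxymethyllithium 28 (not isolated)
Conditions: n-BuLi, THF, −78 °C; then 27, −78 °C; aq. NH4Cl
Reagents that add atoms: none
Why: Tin–lithium exchange gives the α-alkoxymethyllithium, which adds once to the Weinreb amide through the stable chelated tetrahedral adduct to give the α-alkoxy ketone (C1–C5).

Step 16
Reactants: 29 C1–C5 ketone; 19 C6 aldehyde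
Product: 32 aldol adduct (5-OPMB; free 6-OH; C4 ketone), via Z-enol dicyclohexylborinate 30 (not isolated), via dicyclohexylboron aldolate 31 (not isolated)
Conditions: Cy2BCl, Et3N, Et2O, −78 → 0 °C; then 19, −78 → −20 °C; pH 7 buffer, MeOH, 30% H2O2, 0 °C
Reagents that add atoms: none
Why: Boron aldol of an α,α′-dioxygenated ketone: enolization on the CH2OPMB side gives the Z-enol borinate, the chair Zimmerman–Traxler transition state gives the 5,6-syn aldol, and the C3 silyloxy centre (C3–O antiperiplanar to the enolate C–O, aldehyde approaching anti to the C2 chain) should select the enolate face that sets C5 and hence C6 as required.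

Step 17
Reactants: 32 aldol adduct
Product: 33 C6 TBS ether of 32
Conditions: TBSOTf, 2,6-lutidine, CH2Cl2, −78 → 0 °C
Reagents that add atoms: tert-butyldimethylsilyl trifluoromethanesulfonate, CC(C)(C)[Si](C)(C)OS(=O)(=O)C(F)(F)F
Why: Silyl triflate protection of the hindered β-hydroxy ketone at low temperature, without retro-aldol or epimerization.

Step 18
Reactants: 33 C4 ketone
Product: 34 C4(15)-methylidene compound
Conditions: Cp2Ti(μ-CH2)(μ-Cl)AlMe2 (Tebbe reagent), pyridine, THF/toluene, −40 → 0 °C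
Reagents that add atoms: Tebbe reagent, C[Al](C)C[Ti](Cl)(C1C=CC=C1)C1C=CC=C1
Why: Tebbe methylenation: the non-basic titanium methylidene converts hindered, enolizable α,α′-dioxygenated ketones into 1,1-disubstituted alkenes without epimerization or β-elimination and reacts with the ketone faster than with the pivalate.

Step 19
Reactants: 34 methylidene pivalate
Product: 35 C10 secondary alcohol
Conditions: i-Bu2AlH, CH2Cl2, −78 °C; aq. KNaC4H4O6
Reagents that add atoms: none
Why: Reductive cleavage of the pivalate, orthogonal to the silyl ethers, the PMB ether and the primary chloride.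

Step 20
Reactants: 35 C10 secondary alcohol
Product: 36 C10 thioacetate (inverted at C10)
Conditions: AcSH, PPh3, DIAD, THF, 0 °C → rt
Reagents that add atoms: thioacetic acid, CC(=O)S
Why: Mitsunobu reaction with thioacetic acid: SN2 displacement of the activated unhindered methyl carbinol with inversion forms the S–C10 bond intermolecularly.

Step 21
Reactants: 36 C10 thioacetate
Product: 38 eleven-membered cyclic sulfide (S bridging C1 and C10), via caesium C10 thiolate 37 (not isolated)
Conditions: Cs2CO3, NaI (cat.), MeOH/DMF 1:9, degassed, 50 °C, syringe-pump addition to ca. 1 mM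
Reagents that add atoms: none
Why: Methanolysis of the thioacetate releases the caesium thiolate, which closes the ring by SN2 at the unhindered primary C1 chloride under high dilution (caesium thiolate macrocyclization).

Step 22
Reactants: 38 cyclic sulfide
Product: 40 eleven-membered cyclic sulfone, via cyclic sulfoxide 39 (not isolated)
Conditions: 30% aq. H2O2, (NH4)6Mo7O24·4H2O (cat.), EtOH, 0 °C → rt
Reagents that add atoms: hydrogen peroxide, OO
Why: Molybdate-catalysed peroxide oxidation takes the sulfide through the sulfoxide to the sulfone and leaves the 1,1-disubstituted olefins, the PMB ether and the silyl ethers alone.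

Step 23
Reactants: 40 eleven-membered cyclic sulfone
Product: 43 ten-membered (Z)-1(10)-ene, via C1 α-bromo sulfone 41 (not isolated), via cis-fused episulfone 42 (not isolated)
Conditions: CBr2F2, KOH/Al2O3, t-BuOH/CH2Cl2, 0 °C → rt
Reagents that add atoms: none
Why: Hydroxide on alumina deprotonates the sulfone at C1, the carbanion takes bromine from CBr2F2, a second deprotonation at C10 displaces bromide in a 1,3-elimination to the thiirane 1,1-dioxide 42, and cheletropic loss of SO2 leaves the C1=C10 bond (Ramberg–Bäcklund reaction with in-situ halogenation). The closest known reaction type is the ring contraction of medium and large cyclic sulfones to cycloalkenes under these conditions. The three-membered ring closes 3-exo-tet inside the eleven-membered thiacycle and its collapse turns that thiacycle into the ten-membered carbocycle, so the carbocycle arises by contraction and not by an end-to-end C–C cyclization. No stereocentre is formed and the C10 centre is erased; the only stereochemical element is the olefin geometry, which follows from stereospecific SO2 loss out of the cis-fused episulfone, the low-strain ring fusion here, reached directly or by base equilibration at its C1–H. The step needs Z selectivity and must spare the two 1,1-disubstituted olefins and the silyl and PMB ethers: ring strain should secure the former, and CBr2F2 (whose CF2 by-product does not add to unactivated alkenes) with a solid base should secure the latter, while the site of bromination is irrelevant because both α-carbons carry a proton.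

Step 24
Reactants: 43 (Z)-1(10)-ene with 5-OPMB
Product: 44 C5 allylic alcohol
Conditions: DDQ, CH2Cl2/pH 7 phosphate buffer 10:1, 0 °C
Reagents that add atoms: none
Why: Oxidative PMB cleavage through the benzylic oxocarbenium ion, buffered so that the silyl ethers stay.

Step 25
Reactants: 44 C5 allylic alcohol; 45 angelic acid
Product: 47 C5 angelate, via angelic trichlorobenzoic anhydride 46 (not isolated)
Conditions: 45, 2,4,6-trichlorobenzoyl chloride, Et3N, toluene, rt; then 44, 75 °C
Reagents that add atoms: none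
Why: Acylation by the preformed mixed anhydride without a nucleophilic catalyst (Yamaguchi-type esterification), conditions under which the angeloyl group is transferred without Z-to-E isomerization to the tiglate.

Step 26
Reactants: 47 C5 angelate
Product: 48 8,12-diol
Conditions: HF·pyridine, pyridine, THF, 0 °C
Reagents that add atoms: none
Why: Buffered HF·pyridine removes the secondary TES ether and the primary allylic TBS ether much faster than the two hindered secondary TBS ethers at C3 and C6.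

Step 27
Reactants: 48 8,12-diol
Product: 51 trans-fused α-methylene-γ-butyrolactone (12,8-olide), via C12 hydroxy enal 49 (not isolated), via C12 lactol 50 (not isolated)
Conditions: TEMPO (2,2,6,6-tetramethylpiperidin-1-oxyl, cat.), PhI(OAc)2, CH2Cl2, rt
Reagents that add atoms: none
Why: Oxoammonium oxidation of the primary allylic alcohol, lactol formation with the C8 hydroxyl and a second oxidation give the lactone (oxidative lactonization of a 1,4-diol); C6 is still silylated, so only the 8,12-olide can form.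

Step 28
Reactants: 51 12,8-olide with C1=C10
Product: 52 (1S,10R)-1,10-epoxide
Conditions: mCPBA, NaHCO3, CH2Cl2, 0 °C
Reagents that add atoms: 3-chloroperoxybenzoic acid, O=C(OO)c1cccc(Cl)c1
Why: Prilezhaev epoxidation of the only electron-rich olefin (the other three are conjugated or flanked by allylic oxygens); the peracid should add to the β face, anti to the homoallylic C3 silyloxy group and the C8 lactone oxygen on the α face, and the Z geometry gives the cis-epoxide stereospecifically.

Step 29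
Reactants: 52 bis-TBS epoxy lactone
Product: 53 3,6-diol
Conditions: HF·pyridine, pyridine, THF, 0 °C → rt
Reagents that add atoms: none
Why: Fluoride cleavage of the two remaining secondary TBS ethers under buffered, weakly acidic conditions that the epoxide, the angelate and the lactone should tolerate.

Step 30
Reactants: 53 3,6-diol
Product: 54 CNP0348992.1
Conditions: activated MnO2, CH2Cl2, rt
Reagents that add atoms: none
Why: MnO2 oxidizes only the allylic C3 alcohol, giving the α-methylene ketone, and leaves the non-allylic C6 alcohol untouched.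

**Compound list**

1 | 4-methyl hydrogen itaconate (4-methoxy-2-methylidene-4-oxobutanoic acid) | C=C(CC(=O)OC)C(=O)O | starting material
2 | isobutyl carbonic mixed anhydride of 1 (formed in the flask) | C=C(CC(=O)OC)C(=O)OC(=O)OCC(C)C | intermediate
3 | methyl 3-(hydroxymethyl)but-3-enoate | C=C(CO)CC(=O)OC | intermediate
4 | methyl 3-[(tert-butyldimethylsilyloxy)methyl]but-3-enoate | C=C(CO[Si](C)(C)C(C)(C)C)CC(=O)OC | intermediate
5 | 3-[(tert-butyldimethylsilyloxy)methyl]but-3-enoic acid | C=C(CO[Si](C)(C)C(C)(C)C)CC(=O)O | intermediate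
6 | (S)-4-benzyloxazolidin-2-one | O=C1N[C@@H](Cc2ccccc2)CO1 | starting material
7 | pivalic mixed anhydride of 5 (formed in the flask) | C=C(CO[Si](C)(C)C(C)(C)C)CC(=O)OC(=O)C(C)(C)C | intermediate
8 | N-lithio-(S)-4-benzyloxazolidin-2-one (formed in the flask) | [Li]N1[C@@H](Cc2ccccc2)COC1=O | intermediate
9 | (S)-4-benzyl-3-{3-[(tert-butyldimethylsilyloxy)methyl]but-3-enoyl}oxazolidin-2-one | C=C(CO[Si](C)(C)C(C)(C)C)CC(=O)N1[C@@H](Cc2ccccc2)COC1=O | intermediate
10 | (R)-pent-4-en-2-ol | C[C@@H](O)CC=C | starting material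
11 | (R)-pent-4-en-2-yl pivalate | C[C@@H](OC(=O)C(C)(C)C)CC=C | intermediate
12 | secondary ozonide of 11, (2R)-1-(1,2,4-trioxolan-3-yl)propan-2-yl pivalate (both epimers at the trioxolane carbon; formed in the flask) | C[C@@H](OC(=O)C(C)(C)C)CC1OOCO1 | intermediate
13 | (R)-4-oxobutan-2-yl pivalate | C[C@@H](OC(=O)C(C)(C)C)CC=O | intermediate
14 | Z(O) di-n-butylboron dienolate of 9 (formed in the flask) | C=C(CO[Si](C)(C)C(C)(C)C)/C=C(\OB(CCCC)CCCC)N1[C@@H](Cc2ccccc2)COC1=O | intermediate
15 | O-(di-n-butylboryl) aldolate of 16 (formed in the flask) | C[C@@H](OC(=O)C(C)(C)C)C[C@@H](OB(CCCC)CCCC)[C@H](C(=C)CO[Si](C)(C)C(C)(C)C)C(=O)N1[C@@H](Cc2ccccc2)COC1=O | intermediate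
16 | (S)-4-benzyl-3-[(2S,3R,5R)-2-[3-(tert-butyldimethylsilyloxy)prop-1-en-2-yl]-3-hydroxy-5-(pivaloyloxy)hexanoyl]oxazolidin-2-one | C[C@@H](OC(=O)C(C)(C)C)C[C@@H](O)[C@H](C(=C)CO[Si](C)(C)C(C)(C)C)C(=O)N1[C@@H](Cc2ccccc2)COC1=O | intermediate
17 | (S)-4-benzyl-3-[(2S,3R,5R)-2-[3-(tert-butyldimethylsilyloxy)prop-1-en-2-yl]-5-(pivaloyloxy)-3-(triethylsilyloxy)hexanoyl]oxazolidin-2-one | C[C@@H](OC(=O)C(C)(C)C)C[C@@H](O[Si](CC)(CC)CC)[C@H](C(=C)CO[Si](C)(C)C(C)(C)C)C(=O)N1[C@@H](Cc2ccccc2)COC1=O | intermediate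
18 | (2R,4R,5R)-5-[3-(tert-butyldimethylsilyloxy)prop-1-en-2-yl]-6-hydroxy-4-(triethylsilyloxy)hexan-2-yl pivalate | C[C@@H](OC(=O)C(C)(C)C)C[C@@H](O[Si](CC)(CC)CC)[C@H](C(=C)CO[Si](C)(C)C(C)(C)C)CO | intermediate
19 | (2R,4R,5S)-5-[3-(tert-butyldimethylsilyloxy)prop-1-en-2-yl]-6-oxo-4-(triethylsilyloxy)hexan-2-yl pivalate | C[C@@H](OC(=O)C(C)(C)C)C[C@@H](O[Si](CC)(CC)CC)[C@H](C(=C)CO[Si](C)(C)C(C)(C)C)C=O | intermediate
20 | tributyl(iodomethyl)stannane | CCCC[Sn](CCCC)(CCCC)CI | starting material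
21 | 4-methoxybenzyl alcohol | COc1ccc(CO)cc1 | starting material
22 | sodium 4-methoxybenzyl oxide (formed in the flask) | [Na+].[O-]Cc1ccc(OC)cc1 | intermediate
23 | tributyl[(4-methoxybenzyloxy)methyl]stannane | CCCC[Sn](CCCC)(CCCC)COCc1ccc(OC)cc1 | intermediate
24 | (S)-3-hydroxydihydrofuran-2(3H)-one ((S)-α-hydroxy-γ-butyrolactone) | O[C@H]1CCOC1=O | starting material
25 | (S)-3-(tert-butyldimethylsilyloxy)dihydrofuran-2(3H)-one | CC(C)(C)[Si](C)(C)O[C@H]1CCOC1=O | intermediate
26 | (S)-2-(tert-butyldimethylsilyloxy)-4-hydroxy-N-methoxy-N-methylbutanamide | OCC[C@H](O[Si](C)(C)C(C)(C)C)C(=O)N(C)OC | intermediate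
27 | (S)-2-(tert-butyldimethylsilyloxy)-4-chloro-N-methoxy-N-methylbutanamide | ClCC[C@H](O[Si](C)(C)C(C)(C)C)C(=O)N(C)OC | intermediate
28 | [(4-methoxybenzyloxy)methyl]lithium (formed in the flask) | [Li]COCc1ccc(OC)cc1 | intermediate
29 | (S)-3-(tert-butyldimethylsilyloxy)-5-chloro-1-(4-methoxybenzyloxy)pentan-2-one | ClCC[C@H](O[Si](C)(C)C(C)(C)C)C(=O)COCc1ccc(OC)cc1 | intermediate
30 | Z-enol dicyclohexylborinate of 29 (formed in the flask) | ClCC[C@H](O[Si](C)(C)C(C)(C)C)/C(OB(C1CCCCC1)C1CCCCC1)=C/OCc1ccc(OC)cc1 | intermediate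
31 | O-(dicyclohexylboryl) aldolate of 32 (formed in the flask) | ClCC[C@H](O[Si](C)(C)C(C)(C)C)C(=O)[C@H](OCc1ccc(OC)cc1)[C@@H](OB(C1CCCCC1)C1CCCCC1)[C@@H](C(=C)CO[Si](C)(C)C(C)(C)C)[C@H](O[Si](CC)(CC)CC)C[C@H](OC(=O)C(C)(C)C)C | intermediate
32 | (3S,5R,6S,7R,8R,10R)-3-(tert-butyldimethylsilyloxy)-7-[3-(tert-butyldimethylsilyloxy)prop-1-en-2-yl]-1-chloro-6-hydroxy-5-(4-methoxybenzyloxy)-4-oxo-8-(triethylsilyloxy)undecan-10-yl pivalate (chain numbered from the chloride, as in the germacranolide) | ClCC[C@H](O[Si](C)(C)C(C)(C)C)C(=O)[C@H](OCc1ccc(OC)cc1)[C@@H](O)[C@@H](C(=C)CO[Si](C)(C)C(C)(C)C)[C@H](O[Si](CC)(CC)CC)C[C@H](OC(=O)C(C)(C)C)C | intermediate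
33 | (3S,5R,6S,7S,8R,10R)-3,6-bis(tert-butyldimethylsilyloxy)-7-[3-(tert-butyldimethylsilyloxy)prop-1-en-2-yl]-1-chloro-5-(4-methoxybenzyloxy)-4-oxo-8-(triethylsilyloxy)undecan-10-yl pivalate | ClCC[C@H](O[Si](C)(C)C(C)(C)C)C(=O)[C@H](OCc1ccc(OC)cc1)[C@@H](O[Si](C)(C)C(C)(C)C)[C@@H](C(=C)CO[Si](C)(C)C(C)(C)C)[C@H](O[Si](CC)(CC)CC)C[C@H](OC(=O)C(C)(C)C)C | intermediate
34 | (3S,5S,6S,7S,8R,10R)-3,6-bis(tert-butyldimethylsilyloxy)-7-[3-(tert-butyldimethylsilyloxy)prop-1-en-2-yl]-1-chloro-5-(4-methoxybenzyloxy)-4-methylidene-8-(triethylsilyloxy)undecan-10-yl pivalate | ClCC[C@H](O[Si](C)(C)C(C)(C)C)C(=C)[C@H](OCc1ccc(OC)cc1)[C@@H](O[Si](C)(C)C(C)(C)C)[C@@H](C(=C)CO[Si](C)(C)C(C)(C)C)[C@H](O[Si](CC)(CC)CC)C[C@H](OC(=O)C(C)(C)C)C | intermediate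
35 | (3S,5S,6S,7S,8R,10R)-3,6-bis(tert-butyldimethylsilyloxy)-7-[3-(tert-butyldimethylsilyloxy)prop-1-en-2-yl]-1-chloro-5-(4-methoxybenzyloxy)-4-methylidene-8-(triethylsilyloxy)undecan-10-ol | ClCC[C@H](O[Si](C)(C)C(C)(C)C)C(=C)[C@H](OCc1ccc(OC)cc1)[C@@H](O[Si](C)(C)C(C)(C)C)[C@@H](C(=C)CO[Si](C)(C)C(C)(C)C)[C@H](O[Si](CC)(CC)CC)C[C@H](O)C | intermediate
36 | S-[(3S,5S,6S,7S,8R,10S)-3,6-bis(tert-butyldimethylsilyloxy)-7-[3-(tert-butyldimethylsilyloxy)prop-1-en-2-yl]-1-chloro-5-(4-methoxybenzyloxy)-4-methylidene-8-(triethylsilyloxy)undecan-10-yl] ethanethioate | ClCC[C@H](O[Si](C)(C)C(C)(C)C)C(=C)[C@H](OCc1ccc(OC)cc1)[C@@H](O[Si](C)(C)C(C)(C)C)[C@@H](C(=C)CO[Si](C)(C)C(C)(C)C)[C@H](O[Si](CC)(CC)CC)C[C@@H](SC(C)=O)C | intermediate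
37 | caesium C10 thiolate obtained from 36 by loss of the acetyl group (formed in the flask) | ClCC[C@H](O[Si](C)(C)C(C)(C)C)C(=C)[C@H](OCc1ccc(OC)cc1)[C@@H](O[Si](C)(C)C(C)(C)C)[C@@H](C(=C)CO[Si](C)(C)C(C)(C)C)[C@H](O[Si](CC)(CC)CC)C[C@@H]([S-])C.[Cs+] | intermediate
38 | eleven-membered cyclic sulfide, sulfur bridging C1 and C10, (3S,5S,6S,7S,8R,10S): 3,6-bis(TBS-oxy), 4-methylidene, 5-(PMB-oxy), 7-[3-(TBS-oxy)prop-1-en-2-yl], 8-(TES-oxy), 10-methyl | C[C@H]1C[C@@H](O[Si](CC)(CC)CC)[C@H](C(=C)CO[Si](C)(C)C(C)(C)C)[C@H](O[Si](C)(C)C(C)(C)C)[C@@H](OCc2ccc(OC)cc2)C(=C)[C@@H](O[Si](C)(C)C(C)(C)C)CCS1 | intermediate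
39 | S-oxide of 38 (either configuration at sulfur; formed in the flask) | C[C@H]1C[C@@H](O[Si](CC)(CC)CC)[C@H](C(=C)CO[Si](C)(C)C(C)(C)C)[C@H](O[Si](C)(C)C(C)(C)C)[C@@H](OCc2ccc(OC)cc2)C(=C)[C@@H](O[Si](C)(C)C(C)(C)C)CCS1=O | intermediate
40 | S,S-dioxide of 38, eleven-membered cyclic sulfone (3S,5S,6S,7S,8R,10S) | C[C@H]1C[C@@H](O[Si](CC)(CC)CC)[C@H](C(=C)CO[Si](C)(C)C(C)(C)C)[C@H](O[Si](C)(C)C(C)(C)C)[C@@H](OCc2ccc(OC)cc2)C(=C)[C@@H](O[Si](C)(C)C(C)(C)C)CCS1(=O)=O | intermediate
41 | 1-bromo derivative of sulfone 40 (either C1 epimer; formed in the flask) | C[C@H]1C[C@@H](O[Si](CC)(CC)CC)[C@H](C(=C)CO[Si](C)(C)C(C)(C)C)[C@H](O[Si](C)(C)C(C)(C)C)[C@@H](OCc2ccc(OC)cc2)C(=C)[C@@H](O[Si](C)(C)C(C)(C)C)CC(Br)S1(=O)=O | intermediate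
42 | cis-fused episulfone: thiirane 1,1-dioxide spanning C1 and C10 of the ten-membered ring (one cis-fused diastereomer drawn; formed in the flask) | C[C@@]12S(=O)(=O)[C@H]2C[C@H](O[Si](C)(C)C(C)(C)C)C(=C)[C@H](OCc3ccc(OC)cc3)[C@@H](O[Si](C)(C)C(C)(C)C)[C@@H](C(=C)CO[Si](C)(C)C(C)(C)C)[C@H](O[Si](CC)(CC)CC)C1 | intermediate
43 | (1(10)Z,3S,5S,6S,7S,8R)-3,6,12-tris(tert-butyldimethylsilyloxy)-5-(4-methoxybenzyloxy)-8-(triethylsilyloxy)germacra-1(10),4(15),11(13)-triene | C/C1=C/C[C@H](O[Si](C)(C)C(C)(C)C)C(=C)[C@H](OCc2ccc(OC)cc2)[C@@H](O[Si](C)(C)C(C)(C)C)[C@@H](C(=C)CO[Si](C)(C)C(C)(C)C)[C@H](O[Si](CC)(CC)CC)C1 | intermediate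
44 | (1(10)Z,3S,5S,6S,7S,8R)-3,6,12-tris(tert-butyldimethylsilyloxy)-8-(triethylsilyloxy)germacra-1(10),4(15),11(13)-trien-5-ol | C/C1=C/C[C@H](O[Si](C)(C)C(C)(C)C)C(=C)[C@H](O)[C@@H](O[Si](C)(C)C(C)(C)C)[C@@H](C(=C)CO[Si](C)(C)C(C)(C)C)[C@H](O[Si](CC)(CC)CC)C1 | intermediate
45 | angelic acid, (Z)-2-methylbut-2-enoic acid | C/C=C(/C)C(=O)O | starting material
46 | angelic 2,4,6-trichlorobenzoic anhydride (formed in the flask) | C/C=C(/C)C(=O)OC(=O)c1c(Cl)cc(Cl)cc1Cl | intermediate
47 | (1(10)Z,3S,5S,6S,7S,8R)-3,6,12-tris(tert-butyldimethylsilyloxy)-8-(triethylsilyloxy)germacra-1(10),4(15),11(13)-trien-5-yl angelate | C/C1=C/C[C@H](O[Si](C)(C)C(C)(C)C)C(=C)[C@H](OC(=O)/C(C)=C\C)[C@@H](O[Si](C)(C)C(C)(C)C)[C@@H](C(=C)CO[Si](C)(C)C(C)(C)C)[C@H](O[Si](CC)(CC)CC)C1 | intermediate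
48 | (1(10)Z,3S,5S,6S,7S,8R)-3,6-bis(tert-butyldimethylsilyloxy)-8,12-dihydroxygermacra-1(10),4(15),11(13)-trien-5-yl angelate | C/C1=C/C[C@H](O[Si](C)(C)C(C)(C)C)C(=C)[C@H](OC(=O)/C(C)=C\C)[C@@H](O[Si](C)(C)C(C)(C)C)[C@@H](C(=C)CO)[C@H](O)C1 | intermediate
49 | 8-hydroxy-12-oxo analogue of 48 (C12 enal; formed in the flask) | C/C1=C/C[C@H](O[Si](C)(C)C(C)(C)C)C(=C)[C@H](OC(=O)/C(C)=C\C)[C@@H](O[Si](C)(C)C(C)(C)C)[C@@H](C(=C)C=O)[C@H](O)C1 | intermediate
50 | 12,8-lactol of 49 (either C12 epimer; formed in the flask) | C/C1=C/C[C@H](O[Si](C)(C)C(C)(C)C)C(=C)[C@H](OC(=O)/C(C)=C\C)[C@@H](O[Si](C)(C)C(C)(C)C)[C@H]2C(=C)C(O)O[C@@H]2C1 | intermediate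
51 | (1(10)Z,3S,5S,6S,7S,8R)-5-angeloyloxy-3,6-bis(tert-butyldimethylsilyloxy)germacra-1(10),4(15),11(13)-trien-12,8-olide | C/C1=C/C[C@H](O[Si](C)(C)C(C)(C)C)C(=C)[C@H](OC(=O)/C(C)=C\C)[C@@H](O[Si](C)(C)C(C)(C)C)[C@H]2C(=C)C(=O)O[C@@H]2C1 | intermediate
52 | (1S,3S,5S,6S,7S,8R,10R)-5-angeloyloxy-1,10-epoxy-3,6-bis(tert-butyldimethylsilyloxy)germacra-4(15),11(13)-dien-12,8-olide | C[C@@]12O[C@H]2C[C@H](O[Si](C)(C)C(C)(C)C)C(=C)[C@H](OC(=O)/C(C)=C\C)[C@@H](O[Si](C)(C)C(C)(C)C)[C@H]3C(=C)C(=O)O[C@@H]3C1 | intermediate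
53 | (1S,3S,5S,6S,7R,8R,10R)-5-angeloyloxy-1,10-epoxy-3,6-dihydroxygermacra-4(15),11(13)-dien-12,8-olide | C[C@@]12O[C@H]2C[C@H](O)C(=C)[C@H](OC(=O)/C(C)=C\C)[C@@H](O)[C@H]3C(=C)C(=O)O[C@@H]3C1 | intermediate
54 | CNP0348992.1, (1S,5S,6S,7R,8R,10R)-5-angeloyloxy-1,10-epoxy-6-hydroxy-3-oxogermacra-4(15),11(13)-dien-12,8-olide | C=C1C(=O)O[C@@H]2C[C@@]3(C)O[C@H]3CC(=O)C(=C)[C@H](OC(=O)/C(C)=C\C)[C@@H](O)[C@@H]12 | target

**Count and risks**

Total steps: 30. Longest linear sequence: 23 steps (steps 1–4, 7–10 and 16–30).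

Steps most likely to fail:

1. Step 21 (thiacycle closure). Intermolecular S-alkylation and disulfide formation may outrun the entropically unfavourable closure of the eleven-membered ring by the hindered secondary thiolate. The fallback sets out from 35 and comes back at 38, with the roles of the two carbons reversed. KSC(O)CH3 with NaI in DMF displaces the primary chloride to give the C1 thioacetate with free C10 hydroxyl F1. MsCl/Et3N converts it into the C1 thioacetate C10 mesylate F2. Slow addition of F2 to Cs2CO3 in MeOH/DMF releases the unhindered caesium C1 thiolate F3, which closes the ring by SN2 at C10. The inversion at C10 gives the same configuration as the Mitsunobu route, hence 38.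

2. Step 23 (ring contraction). Bromine transfer to the hindered sulfone on the alumina surface may stall, or prolonged exposure to base may erode the olefin geometry or the silyl ethers. The fallback sets out from 40 and comes back at 43, separating halogenation from extrusion. n-BuLi in THF at −78 °C gives the C1-lithiated sulfone F4, which is quenched with C2Cl6 to the isolated C1 α-chloro sulfone F5. KOt-Bu in THF at −78 → 0 °C then effects the 1,3-elimination through 42 and SO2 loss under kinetic conditions (classical two-stage Ramberg–Bäcklund reaction).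

3. Step 28 (epoxidation). The peracid may deliver oxygen to the α face if that proves to be the exposed face of the folded ring. The fallback sets out from 51 and comes back at 52 and inverts the facial outcome by a halohydrin sequence. N-Bromosuccinimide in aqueous THF at 0 °C forms the bromonium ion on the exposed face and water opens it at the tertiary C10 from the opposite side, giving the 1α-bromo-10β-hydroxy bromohydrin F6. K2CO3 in acetone closes the oxirane by backside displacement at C1, which places the oxygen on the β face.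

Further compounds
F1 | step 21 | S-[(3S,5S,6S,7S,8R,10R)-3,6-bis(tert-butyldimethylsilyloxy)-7-[3-(tert-butyldimethylsilyloxy)prop-1-en-2-yl]-10-hydroxy-5-(4-methoxybenzyloxy)-4-methylidene-8-(triethylsilyloxy)undecyl] ethanethioate | CC(=O)SCC[C@H](O[Si](C)(C)C(C)(C)C)C(=C)[C@H](OCc1ccc(OC)cc1)[C@@H](O[Si](C)(C)C(C)(C)C)[C@@H](C(=C)CO[Si](C)(C)C(C)(C)C)[C@H](O[Si](CC)(CC)CC)C[C@H](O)C
F2 | step 21 | C10 methanesulfonate of F1 | CC(=O)SCC[C@H](O[Si](C)(C)C(C)(C)C)C(=C)[C@H](OCc1ccc(OC)cc1)[C@@H](O[Si](C)(C)C(C)(C)C)[C@@H](C(=C)CO[Si](C)(C)C(C)(C)C)[C@H](O[Si](CC)(CC)CC)C[C@H](OS(C)(=O)=O)C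
F3 | step 21 | caesium C1 thiolate obtained from F2 by loss of the acetyl group (formed in the flask) | [Cs+].[S-]CC[C@H](O[Si](C)(C)C(C)(C)C)C(=C)[C@H](OCc1ccc(OC)cc1)[C@@H](O[Si](C)(C)C(C)(C)C)[C@@H](C(=C)CO[Si](C)(C)C(C)(C)C)[C@H](O[Si](CC)(CC)CC)C[C@H](OS(C)(=O)=O)C
F4 | step 23 | C1-lithiated sulfone 40 (formed in the flask) | C[C@H]1C[C@@H](O[Si](CC)(CC)CC)[C@H](C(=C)CO[Si](C)(C)C(C)(C)C)[C@H](O[Si](C)(C)C(C)(C)C)[C@@H](OCc2ccc(OC)cc2)C(=C)[C@@H](O[Si](C)(C)C(C)(C)C)CC([Li])S1(=O)=O
F5 | step 23 | 1-chloro derivative of sulfone 40 (either C1 epimer) | C[C@H]1C[C@@H](O[Si](CC)(CC)CC)[C@H](C(=C)CO[Si](C)(C)C(C)(C)C)[C@H](O[Si](C)(C)C(C)(C)C)[C@@H](OCc2ccc(OC)cc2)C(=C)[C@@H](O[Si](C)(C)C(C)(C)C)CC(Cl)S1(=O)=O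
F6 | step 28 | 1α-bromo-10β-hydroxy bromohydrin of 51, 5-angeloyloxy-1-bromo-3,6-bis(tert-butyldimethylsilyloxy)-10-hydroxygermacra-4(15),11(13)-dien-12,8-olide | C[C@]1(O)[C@H](Br)C[C@H](O[Si](C)(C)C(C)(C)C)C(=C)[C@H](OC(=O)/C(C)=C\C)[C@@H](O[Si](C)(C)C(C)(C)C)[C@H]2C(=C)C(=O)O[C@@H]2C1
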